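All runs are simulated for an exercise.

Early on, the two earlier runs part: Sunday's links read 20% at 1.50 h and the later readings stay near there, while Friday's read 58% at 4.00 h and the later readings stay near that.

| setting | Friday's | Sunday's | alpha | beta |
|---|---|---|---|---|
| first end groups | 0.061 M (fed, over 80 min) | 0.20 M (fed, over 80 min) | 0.050 M (fed, over 80 min) | 0.15 M (fed, over 80 min) |
| second end groups | 0.0475 M | 0.0475 M | 0.0475 M | 0.0475 M |
| protic impurity | 0.050 M | 0.050 M | 0.0500 M | 0.0500 M |
| remark | run made earlier | run made earlier |  |  |
| time |  |  | 12 h | 12 h |

| Friday's: time / h | Friday's: links / % | Sunday's: time / h | Sunday's: links / % |
|---|---|---|---|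
| 1.50 | 35 | 1.50 | 20 |
| 4.00 | 58 | 4.00 | 21 |
| 8.00 | 57 | 8.00 | 22 |
| 12.0 | 59 | 12.0 | 22 |

(scatter of a reading: 1.5 percentage points)

- each molecule carries two end groups: a chain counts once for every two ends that are left, dead ends included; the units are half of the end groups of the two monomers charged

1. which of the two ends with the longer chains by the average number of monomer units in a chain (unreacted monomers counted as chains of one) ("neither" if they lie within 10%) (alpha / beta / neither)
2. average number of monomer units in a chain (unreacted monomers counted as chains of one) at the end, alpha
3. average number of monomer units in a chain (unreacted monomers counted as chains of one) at the end, beta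

Each link removes two ends, so on the stated count the length is (c(first end groups) + c(second end groups)) / (c(first end groups) + c(second end groups) − 2 c(links)), with charges in the sum.

Turn the question round: what must hold for beta to end longer? A link uses one second end, and in beta second end groups are the limiting reagent, so the balance caps c(links) at the charge of second end groups. Putting that cap into the length gives the sum of the two charges over their difference, the ceiling length, for beta 1.93.

For beta to win, alpha must fall below that ceiling, which needs c(links) in alpha under 0.0234 M. Friday's plateau, from a flask with 0.061 M of first end groups and the same second end groups, reads 0.0354 M on average, above that bound, so we expect alpha to clear it.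

Our own reckoning carries Friday's links over to alpha and gives a length of 3.65. Alpha is charged with less first end groups than Friday, so we commit to something under that. Sunday's plateau puts beta near 1.78.

The forecast says alpha, with alpha at 2.56 (2.35 to 2.8) and beta at 1.8 (1.7 to 1.93): “The surplus and capped ends shorten beta, so alpha ends longer.” Our alpha stands above its range.

The flasks give alpha as the longer: alpha 3.32, above the forecast's range and below our figure, and beta 1.70.

    first end groups + second end groups ⇌ links + released group (K = 170, k = 22.0 L mol⁻¹ h⁻¹)
    second end groups + protic impurity → quenched reagent (k = 3.80 L mol⁻¹ h⁻¹)
    released group → by-product carried off (k = 0.300 h⁻¹)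

The difference in first end groups is the main reason beta ends shorter: beta gives 1.70, and without that difference 3.32. Beta stays under its ceiling, with second end groups down to 0.00710% of their charge and 0.00687 M of quenched reagent formed. The neighbour flask charged with 0.20 M of first end groups has a ceiling of 1.62 and gives 1.51.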